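**Strategy**

The route rests on cutting the farnesyl side chain (C1'–C12') at its C5'–C6' sp3–sp2 bond. The key step exploits the 1,5-diene C2'=C3'–C4'H2–C5'H2–C6'=C7': the saturated C4'–C5' bridge is a hydroborated vinyl group in disguise. The precursor is the complete, masked epoxycyclohexenone ring (C1 dimethyl ketal, C5/C6 epoxide, C4 and C1' silyl ethers) carrying a C1'–C5' 3-methylpenta-2,4-dienyl arm. 9-BBN hydroborates only its terminal C4'=C5' alkene, and one-pot B-alkyl Suzuki–Miyaura coupling with (E)-1-iodo-2,6-dimethylhepta-1,5-diene attaches the C9 terminus with both E-trisubstituted alkenes defined. Ring stereocentres derive from one catalyst-set carbinol (C1') via directed epoxidation and epoxy ketone reduction; hydroxymethylation and acetylation follow.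

Key step: step 13

Remark on numbering: locants are those of the target. Ring: C1 (C=O), C2 (bears CH2OAc), C3, C4 (CHOH), C5 and C6 (epoxide). Side chain: C1'–C12'. "As in the target" means the spatial arrangement of the target (4S,5R,6R,1'S), whatever the formal CIP label of the intermediate; the SMILES are authoritative.

Assumption: trityl hydroperoxide, (−)-MIB, TEEDA (N,N,N',N'-tetraethylethylenediamine) and 9-BBN are treated as purchasable reagents.

**Route**

Step 1
Reactants: 1 prop-2-yn-1-ol
Product: 3 (E)-3-iodo-2-methylprop-2-en-1-ol, via alkenylalane 2 (not isolated)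
Conditions: AlMe3, Cp2ZrCl2 (cat.), CH2Cl2, 0 °C → rt; then I2, THF, −30 → 0 °C
Reagents that add atoms: trimethylaluminium C[Al](C)C; iodine II
Why: Negishi zirconium-catalysed carboalumination adds CH3 and Al syn across the alkyne with Al on the terminal carbon, and iodinolysis with retention should give only the E iodide.

Step 2
Reactants: 3 (E)-3-iodo-2-methylprop-2-en-1-ol
Product: 4 (E)-3-iodo-2-methylprop-2-enal
Conditions: MnO2, CH2Cl2, rt
Reagents that add atoms: none
Why: Allylic oxidation with activated MnO2 should give the enal without touching the vinyl iodide or the alkene geometry.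

Step 3
Reactants: 4 (E)-3-iodo-2-methylprop-2-enal
Product: 5 (E)-1-iodo-2-methylbuta-1,3-diene
Conditions: Ph3PCH3Br, NaHMDS, THF, 0 °C; then 4, −78 → 0 °C (product kept as a solution)
Reagents that add atoms: methyltriphenylphosphonium bromide C[P+](c1ccccc1)(c1ccccc1)c1ccccc1.[Br-]
Why: Wittig methylenation of the unhindered enal should give the terminal diene and leave the E iodoalkene unchanged.

Step 4
Reactants: 6 6-methylhept-5-en-2-one
Product: 8 6-methylhept-5-en-1-yne, via enol phosphate 7 (not isolated)
Conditions: LDA, THF, −78 °C; ClP(O)(OEt)2, −78 °C → rt; then LDA (2.3 equiv), −78 °C → rt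
Reagents that add atoms: none
Why: Kinetic enolisation at the methyl group, O-phosphorylation and base-induced β-elimination of the terminal enol phosphate (methyl ketone to terminal alkyne conversion) should leave the trisubstituted alkene untouched.

Step 5
Reactants: 8 6-methylhept-5-en-1-yne
Product: 10 (E)-1-iodo-2,6-dimethylhepta-1,5-diene, via alkenylalane 9 (not isolated)
Conditions: AlMe3, Cp2ZrCl2 (cat.), CH2Cl2, rt; then I2, THF, −30 → 0 °C
Reagents that add atoms: trimethylaluminium C[Al](C)C; iodine II
Why: Negishi carboalumination is specific for the terminal alkyne over the trisubstituted alkene and sets the E geometry of the future C6'=C7' alkene by syn addition, which iodinolysis retains.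

Step 6
Reactants: 11 2-hydroxy-5-methoxybenzaldehyde
Product: 12 2-(tert-butyldimethylsilyloxy)-5-methoxybenzaldehyde
Conditions: TBSCl, imidazole, DMF, rt
Reagents that add atoms: tert-butyldimethylsilyl chloride CC(C)(C)[Si](C)(C)Cl
Why: O-Silylation masks the acidic phenol so that the aldehyde can meet an organozinc reagent under ligand control.

Step 7
Reactants: 5 (E)-1-iodo-2-methylbuta-1,3-diene; 12 2-(tert-butyldimethylsilyloxy)-5-methoxybenzaldehyde
Product: 15 (1S,2E)-1-[2-(tert-butyldimethylsilyloxy)-5-methoxyphenyl]-3-methylpenta-2,4-dien-1-ol, via dienyllithium 13 (not isolated), via bis(dienyl)zinc 14 (not isolated)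
Conditions: 5 (2.4 equiv), t-BuLi, Et2O, −78 °C; ZnBr2 (0.5 equiv per Li), −78 → 0 °C; TEEDA, (−)-MIB (10 mol %), toluene; then 12, 0 °C
Reagents that add atoms: none
Why: Iodine–lithium exchange and transmetalation give a configurationally stable dienylzinc, and its amino-alcohol-catalysed asymmetric 1,2-addition (lithium halides sequestered by TEEDA) should deliver the alkenyl group to the Si face of the aryl aldehyde, setting C1' as S with the E alkene retained.

Step 8
Reactants: 15 (1S,2E)-1-[2-(tert-butyldimethylsilyloxy)-5-methoxyphenyl]-3-methylpenta-2,4-dien-1-ol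
Product: 17 2-[(1S,2E)-1-hydroxy-3-methylpenta-2,4-dienyl]-4,4-dimethoxycyclohexa-2,5-dien-1-one, via phenol 16 (not isolated)
Conditions: TBAF, THF, 0 °C; then MeOH, PhI(OAc)2, 0 °C
Reagents that add atoms: methanol CO
Why: Fluoride desilylation frees the phenol, and hypervalent-iodine oxidative dearomatisation in methanol should give the p-quinone monoketal because methanol traps the phenoxenium ion at the methoxy-bearing para carbon; telescoping avoids handling the acid-sensitive o-hydroxybenzylic dienyl alcohol.

Step 9
Reactants: 17 2-[(1S,2E)-1-hydroxy-3-methylpenta-2,4-dienyl]-4,4-dimethoxycyclohexa-2,5-dien-1-one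
Product: 18 epoxy ketone 5,6-epoxy-5-[(1S,2E)-1-hydroxy-3-methylpenta-2,4-dienyl]-1,1-dimethoxycyclohex-2-en-4-one (epoxide as in the target)
Conditions: Ph3COOH, NaHMDS, toluene, −40 °C
Reagents that add atoms: trityl hydroperoxide OOC(c1ccccc1)(c1ccccc1)c1ccccc1
Why: In this alkoxide-directed Weitz–Scheffer epoxidation the C1' sodium alkoxide should bind sodium trityl peroxide and deliver it to C6 of the proximal enone rather than to the remote C2=C3 enone, on the face fixed by A(1,2) strain (C1'–H turned toward the C4 carbonyl, dienyl group anti to the reagent), which sets C5 and C6 as in the target.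

Step 10
Reactants: 18 epoxy ketone
Product: 19 C1'-O-triethylsilyl ether of 18
Conditions: TESCl, imidazole, DMAP (cat.), DMF, rt
Reagents that add atoms: chlorotriethylsilane CC[Si](Cl)(CC)CC
Why: O-Silylation removes the chelating hydroxyl so that the next reduction is not steered by an O–Al chelate, and the mild conditions spare the epoxy ketone and the ketal.

Step 11
Reactants: 19 C1'-O-triethylsilyl ether of 18
Product: 20 C4 alcohol 5,6-epoxy-1,1-dimethoxy-5-[(1S,2E)-3-methyl-1-(triethylsilyloxy)penta-2,4-dienyl]cyclohex-2-en-4-ol (4-OH anti to the epoxide)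
Conditions: DIBAL-H, toluene, −78 °C
Reagents that add atoms: none
Why: Hydride 1,2-reduction of the enone carbonyl by DIBAL-H is expected from the epoxide face (aluminium pre-coordinates to the epoxide oxygen, and the opposite face is screened by the silyloxy-dienyl arm on quaternary C5), giving the C4 alcohol anti to the epoxide as in the target.

Step 12
Reactants: 20 C4 alcohol
Product: 21 bis-TES ether 5,6-epoxy-1,1-dimethoxy-4-(triethylsilyloxy)-5-[(1S,2E)-3-methyl-1-(triethylsilyloxy)penta-2,4-dienyl]cyclohex-2-ene
Conditions: TESCl, imidazole, DMAP (cat.), DMF, rt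
Reagents that add atoms: chlorotriethylsilane CC[Si](Cl)(CC)CC
Why: O-Silylation of the remaining hindered allylic alcohol keeps B–H and aqueous base away from the 2,3-epoxy alcohol (no borinate formation, no Payne rearrangement) in the coupling.

Step 13
Reactants: 21 bis-TES ether (dienyl arm); 10 (E)-1-iodo-2,6-dimethylhepta-1,5-diene
Product: 23 bis-TES farnesyl ketal 5,6-epoxy-1,1-dimethoxy-4-(triethylsilyloxy)-5-[(1S,2E,6E)-3,7,11-trimethyl-1-(triethylsilyloxy)dodeca-2,6,10-trienyl]cyclohex-2-ene, via B-alkyl-9-BBN borane 22 (not isolated)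
Conditions: 9-BBN, THF, 0 °C → rt; then 10, PdCl2(dppf) (cat.), AsPh3, aq. Cs2CO3, DMF, rt
Reagents that add atoms: none
Why: 9-BBN adds syn and anti-Markovnikov to the only monosubstituted alkene of 21 (C4'=C5'), placing boron on C5' (borane 22); Pd(0) then inserts into the C–I bond of 10, the base-activated borate transfers the primary C5' alkyl group to palladium and reductive elimination forms the C5'–C6' bond. The closest known reaction type is the B-alkyl Suzuki–Miyaura coupling of alkene- or diene-derived B-alkyl-9-BBN reagents with (E)-alkenyl iodides. No ring is closed and no stereocentre is created; the E geometry of C6'=C7' is carried over from 10 because oxidative addition and reductive elimination are stereoretentive, and the E C2'=C3' alkene is not touched. The step needs chemoselective hydroboration of one alkene out of three in 21 and regioselective boron delivery to C5': the trisubstituted C2'=C3' alkene and the ring C2=C3 alkene, flanked by the ketal carbon and the silyloxy-bearing C4, should react with the bulky dialkylborane far more slowly than a terminal vinyl group, and 10 is added only after hydroboration is complete. The masking of the ring (C1 ketal, two silyl ethers, no carbonyl or OH) leaves nothing for 9-BBN to reduce, and the bidentate dppf ligand with AsPh3 keeps reductive elimination ahead of β-hydride elimination from the alkylpalladium intermediate.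

Step 14
Reactants: 23 bis-TES farnesyl ketal
Product: 24 diol enone 5,6-epoxy-4-hydroxy-5-[(1S,2E,6E)-1-hydroxy-3,7,11-trimethyldodeca-2,6,10-trienyl]cyclohex-2-en-1-one (ring as in the target)
Conditions: 48% aq. HF, MeCN, 0 °C → rt
Reagents that add atoms: water O
Why: Acidic hydrolysis with aqueous HF should cleave both TES ethers and convert the allylic dimethyl ketal into the conjugated enone in one operation, under conditions that α,β-epoxy ketones of this class and trisubstituted alkenes tolerate.

Step 15
Reactants: 24 diol enone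
Product: 25 triol 5,6-epoxy-4-hydroxy-2-(hydroxymethyl)-5-[(1S,2E,6E)-1-hydroxy-3,7,11-trimethyldodeca-2,6,10-trienyl]cyclohex-2-en-1-one
Conditions: 37% aq. HCHO, DMAP, THF, rt
Reagents that add atoms: formaldehyde C=O
Why: In this Morita–Baylis–Hillman reaction DMAP adds reversibly to C3, the enolate captures formaldehyde at C2 (the only enone α-position) and loss of DMAP restores the enone, now hydroxymethylated.

Step 16
Reactants: 25 triol
Product: 26 target, {(4S,5R,6R)-5,6-epoxy-4-hydroxy-5-[(1S,2E,6E)-1-hydroxy-3,7,11-trimethyldodeca-2,6,10-trienyl]-1-oxocyclohex-2-en-2-yl}methyl acetate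
Conditions: AcCl, 2,4,6-collidine, CH2Cl2, −78 °C
Reagents that add atoms: acetyl chloride CC(Cl)=O
Why: Selective O-acylation at low temperature should discriminate the unhindered primary allylic alcohol from the two secondary alcohols that flank quaternary C5.

**Compound list**

1 | prop-2-yn-1-ol | C#CCO | starting material
2 | alkenylalane: dimethyl[(E)-3-(dimethylalumanyloxy)-2-methylprop-1-enyl]alumane | C[Al](C)/C=C(\C)CO[Al](C)C | intermediate
3 | (E)-3-iodo-2-methylprop-2-en-1-ol | I/C=C(\C)CO | intermediate
4 | (E)-3-iodo-2-methylprop-2-enal | I/C=C(\C)C=O | intermediate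
5 | (E)-1-iodo-2-methylbuta-1,3-diene | I/C=C(\C)C=C | intermediate
6 | 6-methylhept-5-en-2-one | CC(=O)CCC=C(C)C | starting material
7 | enol phosphate: diethyl 6-methylhepta-1,5-dien-2-yl phosphate | C=C(CCC=C(C)C)OP(=O)(OCC)OCC | intermediate
8 | 6-methylhept-5-en-1-yne | C#CCCC=C(C)C | intermediate
9 | alkenylalane: [(E)-2,6-dimethylhepta-1,5-dienyl]dimethylalumane | C[Al](C)/C=C(\C)CCC=C(C)C | intermediate
10 | (E)-1-iodo-2,6-dimethylhepta-1,5-diene | I/C=C(\C)CCC=C(C)C | intermediate
11 | 2-hydroxy-5-methoxybenzaldehyde | COc1ccc(O)c(C=O)c1 | starting material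
12 | 2-(tert-butyldimethylsilyloxy)-5-methoxybenzaldehyde | COc1ccc(O[Si](C)(C)C(C)(C)C)c(C=O)c1 | intermediate
13 | dienyllithium: [(E)-2-methylbuta-1,3-dienyl]lithium | [Li]/C=C(\C)C=C | intermediate
14 | bis(dienyl)zinc: bis[(E)-2-methylbuta-1,3-dienyl]zinc | C=C/C(C)=C/[Zn]/C=C(\C)C=C | intermediate
15 | (1S,2E)-1-[2-(tert-butyldimethylsilyloxy)-5-methoxyphenyl]-3-methylpenta-2,4-dien-1-ol | COc1ccc(O[Si](C)(C)C(C)(C)C)c(c1)[C@@H](O)/C=C(\C)C=C | intermediate
16 | phenol: 2-[(1S,2E)-1-hydroxy-3-methylpenta-2,4-dienyl]-4-methoxyphenol | COc1ccc(O)c(c1)[C@@H](O)/C=C(\C)C=C | intermediate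
17 | 2-[(1S,2E)-1-hydroxy-3-methylpenta-2,4-dienyl]-4,4-dimethoxycyclohexa-2,5-dien-1-one | O=C1C=CC(OC)(OC)C=C1[C@@H](O)/C=C(\C)C=C | intermediate
18 | epoxy ketone: 5,6-epoxy-5-[(1S,2E)-1-hydroxy-3-methylpenta-2,4-dienyl]-1,1-dimethoxycyclohex-2-en-4-one, C5/C6 as in the target | C1=CC(=O)[C@@]2([C@@H](O)/C=C(\C)C=C)O[C@H]2C1(OC)OC | intermediate
19 | C1'-O-TES ether of 18 | C1=CC(=O)[C@@]2([C@@H](O[Si](CC)(CC)CC)/C=C(\C)C=C)O[C@H]2C1(OC)OC | intermediate
20 | C4 alcohol: 5,6-epoxy-1,1-dimethoxy-5-[(1S,2E)-3-methyl-1-(triethylsilyloxy)penta-2,4-dienyl]cyclohex-2-en-4-ol, 4-OH anti to the epoxide, ring as in the target | C1=C[C@H](O)[C@@]2([C@@H](O[Si](CC)(CC)CC)/C=C(\C)C=C)O[C@H]2C1(OC)OC | intermediate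
21 | bis-TES ether of the C4,C1' diol (dienyl arm), ring as in the target | C1=C[C@H](O[Si](CC)(CC)CC)[C@@]2([C@@H](O[Si](CC)(CC)CC)/C=C(\C)C=C)O[C@H]2C1(OC)OC | intermediate
22 | B-alkyl-9-BBN borane: 21 with C5' bonded to the boron of 9-borabicyclo[3.3.1]nonane | C1=C[C@H](O[Si](CC)(CC)CC)[C@@]2([C@@H](O[Si](CC)(CC)CC)/C=C(\C)CCB3C4CCCC3CCC4)O[C@H]2C1(OC)OC | intermediate
23 | bis-TES farnesyl ketal: 5,6-epoxy-1,1-dimethoxy-4-(triethylsilyloxy)-5-[(1S,2E,6E)-3,7,11-trimethyl-1-(triethylsilyloxy)dodeca-2,6,10-trienyl]cyclohex-2-ene, ring as in the target | C1=C[C@H](O[Si](CC)(CC)CC)[C@@]2([C@@H](O[Si](CC)(CC)CC)/C=C(\C)CC/C=C(\C)CCC=C(C)C)O[C@H]2C1(OC)OC | intermediate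
24 | diol enone: 5,6-epoxy-4-hydroxy-5-[(1S,2E,6E)-1-hydroxy-3,7,11-trimethyldodeca-2,6,10-trienyl]cyclohex-2-en-1-one, ring as in the target | C1=C[C@H](O)[C@@]2([C@@H](O)/C=C(\C)CC/C=C(\C)CCC=C(C)C)O[C@H]2C1=O | intermediate
25 | triol: 2-(hydroxymethyl) derivative of 24 | OCC1=C[C@H](O)[C@@]2([C@@H](O)/C=C(\C)CC/C=C(\C)CCC=C(C)C)O[C@H]2C1=O | intermediate
26 | {(4S,5R,6R)-5,6-epoxy-4-hydroxy-5-[(1S,2E,6E)-1-hydroxy-3,7,11-trimethyldodeca-2,6,10-trienyl]-1-oxocyclohex-2-en-2-yl}methyl acetate | CC(=O)OCC1=C[C@H](O)[C@@]2([C@@H](O)/C=C(\C)CC/C=C(\C)CCC=C(C)C)O[C@H]2C1=O | target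

**Totals**

Total step count: 16. Longest linear sequence: 13 steps (steps 1–3, then 7–16).

**Steps most likely to fail**

Step 9 (directed epoxidation). The peroxide may be delivered to the unsubstituted C2=C3 enone instead of C5=C6 (loss of regiocontrol), or the secondary carbinol may give poor facial control. The fallback uses reagent control on a primary alkoxide and creates C1' afterwards. It sets out from 11: NaBH4 reduction gives 2-(hydroxymethyl)-4-methoxyphenol F1; PhI(OAc)2 in MeOH gives 2-(hydroxymethyl)-4,4-dimethoxycyclohexa-2,5-dien-1-one F2; tartrate-mediated nucleophilic epoxidation (Ph3COOH, NaHMDS, the diisopropyl tartrate enantiomer matched to the required face, which a test run must identify) gives the hydroxymethyl epoxy ketone F3; Dess–Martin oxidation gives the epoxy aldehyde F4. Catalyst-controlled addition of bis(dienyl)zinc 14 (generated as in step 7, with (−)-MIB or its enantiomer, whichever gives the 1'S carbinol on this α-chiral aldehyde) to the aldehyde of F4 comes back to the route at 18.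

Step 11 (ketone reduction). Hydride may attack anti to the epoxide oxygen, or with poor facial selectivity, giving the C4 epimer. The fallback accepts the anti-epoxide attack and then inverts C4. It sets out from 19: Luche reduction (NaBH4, CeCl3, MeOH, −78 °C) gives the cis-epoxy alcohol, C4 epimer of 20 F5; Mitsunobu inversion (4-nitrobenzoic acid, PPh3, DIAD) gives the inverted 4-nitrobenzoate of 20 F6; methanolysis (K2CO3, MeOH) comes back to the route at 20.

Step 15 (hydroxymethylation). Amine addition at the hindered C3 may be slow or reversible, and the base may erode the epoxyquinol by aromatisation. The fallback replaces the organocatalytic C–C bond formation by halogenation and cross-coupling. It sets out from 24: α-iodination (I2, pyridine, CH2Cl2) gives the 2-iodoenone, 2-iodo derivative of 24 F7; Stille coupling with (tributylstannyl)methanol (Pd2(dba)3, AsPh3) comes back to the route at 25.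

Further compounds
F1 | step 9 | 2-(hydroxymethyl)-4-methoxyphenol | COc1ccc(O)c(CO)c1
F2 | step 9 | 2-(hydroxymethyl)-4,4-dimethoxycyclohexa-2,5-dien-1-one | O=C1C=CC(OC)(OC)C=C1CO
F3 | step 9 | 5,6-epoxy-5-(hydroxymethyl)-1,1-dimethoxycyclohex-2-en-4-one, epoxide as in the target | C1=CC(=O)[C@@]2(CO)O[C@H]2C1(OC)OC
F4 | step 9 | 5,6-epoxy-1,1-dimethoxy-4-oxocyclohex-2-ene-5-carbaldehyde, epoxide as in the target | C1=CC(=O)[C@@]2(C=O)O[C@H]2C1(OC)OC
F5 | step 11 | C4 epimer of 20 (4-OH syn to the epoxide) | C1=C[C@@H](O)[C@@]2([C@@H](O[Si](CC)(CC)CC)/C=C(\C)C=C)O[C@H]2C1(OC)OC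
F6 | step 11 | 4-nitrobenzoate of 20 | C1=C[C@H](OC(=O)c3ccc(cc3)[N+](=O)[O-])[C@@]2([C@@H](O[Si](CC)(CC)CC)/C=C(\C)C=C)O[C@H]2C1(OC)OC
F7 | step 15 | 2-iodo derivative of 24 | IC1=C[C@H](O)[C@@]2([C@@H](O)/C=C(\C)CC/C=C(\C)CCC=C(C)C)O[C@H]2C1=O
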